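**Retrosynthetic overview**
1. The ester C–O bond and the hindered O1–C8a aryl ether bond of the pyran ring are disconnected together. This gives an O-acetylferuloyl chloride and a seven-membered (3R)-3-methyl-2,3-dihydro-1-benzoxepin-3-ol. The benzoxepinol contracts to the 2H-chromene by a base-induced O-to-O aryl transfer (Smiles type) and is acylated at the primary oxygen it sets free.
2. Enabling feature: in the benzo ring the acetyl carbonyl on C6 stands para to C8a, the carbon that bears pyran O1. O1 (on C2) and the ester oxygen (on the CH2 at C2) sit on vicinal carbons, so a five-membered spiro σ-adduct at C8a can exchange the two oxygens without touching the C2–O bond.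
3. The oxepine ring is opened at its C4=C5 bond (ring-closing metathesis) to an aryl ether of (R)-2-methylbut-3-ene-1,2-diol.
4. This ether comes from 5-vinylacetovanillone (acetovanillone, iodination, vinylation) and the diol monotosylate, which is made from (S)-2-methylglycidol, the only source of chirality.
5. Ring order: the benzo rings are bought, the oxepine ring is formed by metathesis, and the pyran ring arises by contraction of the oxepine ring.

Key step: step 9

Assumption: the stereocentre in the SMILES is C2 of the chromene and is (R) by the CIP ranking O1 > CH2O > C3 > CH3. Both enantiomers of 2-methylglycidol are taken as purchasable in enantiopure form.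

**Route**

Step 1
Reactants: 1 acetovanillone (1-(4-hydroxy-3-methoxyphenyl)ethan-1-one)
Product: 2 5-iodoacetovanillone (1-(4-hydroxy-3-iodo-5-methoxyphenyl)ethan-1-one)
Conditions: NIS (1.05 equiv), TFA (0.2 equiv), MeCN, 0 °C → rt
Reagents that add atoms: N-iodosuccinimide, O=C1CCC(=O)N1I
Why: Electrophilic aromatic iodination, in which the free phenol directs the iodonium equivalent to its only open ortho position because the para position is blocked by the acetyl group.

Step 2
Reactants: 2 5-iodoacetovanillone
Product: 3 5-vinylacetovanillone (1-(3-ethenyl-4-hydroxy-5-methoxyphenyl)ethan-1-one)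
Conditions: CH2=CHBF3K (1.3 equiv), PdCl2(dppf) (3 mol%), Cs2CO3 (3 equiv), THF–H2O (9:1), 75 °C
Reagents that add atoms: potassium vinyltrifluoroborate, C=C[B-](F)(F)F.[K+]
Why: Suzuki–Miyaura vinylation of an aryl iodide with a vinyltrifluoroborate, a coupling that tolerates a free phenol and an aryl ketone.

Step 3
Reactants: 4 (S)-2-methylglycidol ([(2S)-2-methyloxiran-2-yl]methanol)
Product: 6 (2R)-2-methylbut-3-ene-1,2-diol, via sulfonium betaine 5 (not isolated)
Conditions: Me3SI (4.0 equiv), n-BuLi (3.9 equiv), THF, −15 °C; then 4, −15 °C → rt; non-aqueous work-up (solid NH4Cl, filtration)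
Reagents that add atoms: trimethylsulfonium iodide, C[S+](C)C.[I-]
Why: One-carbon epoxide-to-allylic-alcohol homologation with excess dimethylsulfonium methylide, in which the ylide opens the oxirane at its CH2 and further ylide triggers β-elimination of Me2S from 5; the C–O bond at the stereocentre is never broken and a Payne rearrangement of 4 is degenerate, so (S)-4 should give (R)-6, the descriptor changing only through the CIP ranking.

Step 4
Reactants: 6 (2R)-2-methylbut-3-ene-1,2-diol
Product: 7 (2R)-2-hydroxy-2-methylbut-3-en-1-yl 4-methylbenzenesulfonate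
Conditions: TsCl (1.05 equiv), Et3N (1.5 equiv), DMAP (5 mol%), CH2Cl2, 0 °C
Reagents that add atoms: 4-toluenesulfonyl chloride, Cc1ccc(cc1)S(=O)(=O)Cl
Why: Chemoselective sulfonylation, in which the primary hydroxyl reacts while the tertiary allylic hydroxyl is inert at 0 °C and the stereocentre is not involved.

Step 5
Reactants: 3 5-vinylacetovanillone; 7 (2R)-2-hydroxy-2-methylbut-3-en-1-yl 4-methylbenzenesulfonate
Product: 9 1-(3-ethenyl-4-{[(2R)-2-hydroxy-2-methylbut-3-en-1-yl]oxy}-5-methoxyphenyl)ethan-1-one, via (2R)-2-ethenyl-2-methyloxirane 8 (not isolated)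
Conditions: K2CO3 (2.5 equiv), BHT (trace), DMF, 75 °C, sealed tube
Reagents that add atoms: none
Why: The base closes 7 to oxirane 8 (3-exo-tet Williamson closure, helped by the gem-disubstitution) and the phenoxide of 3 opens 8 by SN2 attack at the unsubstituted CH2, the usual regiochemistry of basic epoxide opening, so the C–O bond at the stereocentre is never touched.

Step 6
Reactants: 9 1-(3-ethenyl-4-{[(2R)-2-hydroxy-2-methylbut-3-en-1-yl]oxy}-5-methoxyphenyl)ethan-1-one
Product: 10 1-[(3R)-3-hydroxy-9-methoxy-3-methyl-2,3-dihydro-1-benzoxepin-7-yl]ethan-1-one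
Conditions: second-generation Grubbs catalyst (5 mol%), 1,4-benzoquinone (10 mol%), CH2Cl2 (5 mM), 40 °C; chromatography on Et3N-washed silica
Reagents that add atoms: none
Why: Ring-closing metathesis of a styrene with a vinyl carbinol, which a free allylic hydroxyl is known to speed up; the seven-membered ring enforces the Z olefin and the stereocentre is a spectator.

Step 7
Reactants: 11 (E)-ferulic acid
Product: 12 (E)-3-(4-acetoxy-3-methoxyphenyl)prop-2-enoic acid
Conditions: Ac2O (2.5 equiv), pyridine, rt; then H2O
Reagents that add atoms: acetic anhydride, CC(=O)OC(C)=O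
Why: Standard O-acetylation of a phenol, with any mixed anhydride at the acid function hydrolysed on the aqueous quench.

Step 8
Reactants: 12 (E)-3-(4-acetoxy-3-methoxyphenyl)prop-2-enoic acid
Product: 13 (E)-3-(4-acetoxy-3-methoxyphenyl)prop-2-enoyl chloride
Conditions: (COCl)2 (1.3 equiv), DMF (cat.), CH2Cl2, 0 °C → rt
Reagents that add atoms: oxalyl chloride, O=C(Cl)C(=O)Cl
Why: Acid chloride formation through the catalytic Vilsmeier-type chloroiminium species, which leaves the aryl acetate and the E olefin untouched.

Step 9
Reactants: 10 1-[(3R)-3-hydroxy-9-methoxy-3-methyl-2,3-dihydro-1-benzoxepin-7-yl]ethan-1-one; 13 (E)-3-(4-acetoxy-3-methoxyphenyl)prop-2-enoyl chloride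
Product: 18 [(2R)-6-acetyl-8-methoxy-2-methyl-2H-chromen-2-yl]methyl (E)-3-(4-acetoxy-3-methoxyphenyl)prop-2-enoate, via tertiary potassium alkoxide 14 (not isolated), via spiro σ-adduct 15 (not isolated), via primary potassium alkoxide 16 (not isolated), via chromenylmethanol 17 (not isolated)
Conditions: KOt-Bu (1.05 equiv), THF–DMPU (5:1), 0 → 40 °C, dark; then −20 °C, DMAP·HCl (1.1 equiv); then 13 (1.3 equiv), −20 °C → rt
Reagents that add atoms: none
Why: Proposed new method: KOt-Bu turns 10 into the tertiary alkoxide 14, whose oxygen adds to C9a, the benzo-ring carbon that carries the oxepine oxygen, to give the spiro σ-adduct 15 with the charge resting on the para acetyl oxygen; 15 expels the primary oxygen and so trades the seven-membered oxepine for the six-membered pyran (16), after which DMAP·HCl sets free alcohol 17 and DMAP, and 13 acylates the only unhindered hydroxyl. The closest known reaction type is the base-induced O-to-O Smiles rearrangement of 2-aryloxyethanols, which has been shown for open-chain, nitro-activated aryl ethers but not for a ketone-activated aryl ether or as a ring contraction. The new C–O bond closes the dioxolane of 15 in a 5-exo-trig mode and, seen from the nascent pyran, in a 6-endo-trig mode, and 15 has the unstrained 6,8-dioxabicyclo[3.2.1]oct-2-ene frame known from levoglucosenone. No stereocentre is made or broken in the product: the C3–O bond of 10 stays intact, so (3R)-10 should map onto (2R)-17 with retention, and the transient spiro carbon of 15 is dictated by the bicyclic frame and vanishes again. The step needs ipso attack to win over 3-exo-tet displacement of the aryloxide at the neighbouring CH2 and over enolate chemistry of the acetyl group; the five-membered transition state, the para acetyl and ortho styryl acceptors, and a single equivalent of an alkoxide base rather than an amide base should secure this. The direction is set by the loss of oxepine strain and by the change from a tertiary to a primary alkoxide, and buffering before the acid chloride arrives keeps the aryl acetate of 13 and any acetyl enolate out of the acylation.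

Step 10
Reactants: 18 [(2R)-6-acetyl-8-methoxy-2-methyl-2H-chromen-2-yl]methyl (E)-3-(4-acetoxy-3-methoxyphenyl)prop-2-enoate
Product: 19 [(2R)-6-acetyl-8-methoxy-2-methyl-2H-chromen-2-yl]methyl (E)-ferulate (target CNP0168033.1)
Conditions: pyrrolidine (3 equiv), CH2Cl2, 0 °C → rt, dark
Reagents that add atoms: none
Why: Chemoselective aminolysis, in which the aryl acetate is an activated ester and should be cleaved by pyrrolidine far faster than the hindered neopentyl-type cinnamate, while the stereocentre and the E olefin are not affected.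

**Compound list**
1 | acetovanillone | CC(=O)c1ccc(O)c(OC)c1 | starting material
2 | 5-iodoacetovanillone | CC(=O)c1cc(I)c(O)c(OC)c1 | intermediate
3 | 5-vinylacetovanillone | CC(=O)c1cc(C=C)c(O)c(OC)c1 | intermediate
4 | (S)-2-methylglycidol | C[C@]1(CO)CO1 | starting material
5 | [(3R)-4-hydroxy-3-methyl-3-oxidobutyl]dimethylsulfonium (betaine) | C[C@]([O-])(CO)CC[S+](C)C | intermediate
6 | (2R)-2-methylbut-3-ene-1,2-diol | C[C@](O)(CO)C=C | intermediate
7 | (2R)-2-hydroxy-2-methylbut-3-en-1-yl 4-methylbenzenesulfonate | C[C@](O)(COS(=O)(=O)c1ccc(C)cc1)C=C | intermediate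
8 | (2R)-2-ethenyl-2-methyloxirane | C[C@]1(CO1)C=C | intermediate
9 | 1-(3-ethenyl-4-{[(2R)-2-hydroxy-2-methylbut-3-en-1-yl]oxy}-5-methoxyphenyl)ethan-1-one | C[C@](O)(COc1c(OC)cc(C(C)=O)cc1C=C)C=C | intermediate
10 | 1-[(3R)-3-hydroxy-9-methoxy-3-methyl-2,3-dihydro-1-benzoxepin-7-yl]ethan-1-one | C[C@]1(O)COc2c(OC)cc(C(C)=O)cc2C=C1 | intermediate
11 | (E)-ferulic acid | COc1cc(/C=C/C(=O)O)ccc1O | starting material
12 | (E)-3-(4-acetoxy-3-methoxyphenyl)prop-2-enoic acid | COc1cc(/C=C/C(=O)O)ccc1OC(C)=O | intermediate
13 | (E)-3-(4-acetoxy-3-methoxyphenyl)prop-2-enoyl chloride | COc1cc(/C=C/C(=O)Cl)ccc1OC(C)=O | intermediate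
14 | potassium (3R)-7-acetyl-9-methoxy-3-methyl-2,3-dihydro-1-benzoxepin-3-olate | C[C@]1([O-])COc2c(OC)cc(C(C)=O)cc2C=C1.[K+] | intermediate
15 | potassium salt of the spiro σ-adduct (6,8-dioxabicyclo[3.2.1]oct-2-ene whose ketal bridgehead is the former C9a; cyclohexadienylidene enolate of the acetyl group) | CC([O-])=C1C=C(OC)[C@]23OC[C@](C)(O2)C=CC3=C1.[K+] | intermediate
16 | potassium [(2R)-6-acetyl-8-methoxy-2-methyl-2H-chromen-2-yl]methanolate | [O-]C[C@@]1(C)C=Cc2cc(C(C)=O)cc(OC)c2O1.[K+] | intermediate
17 | 1-[(2R)-2-(hydroxymethyl)-8-methoxy-2-methyl-2H-chromen-6-yl]ethan-1-one | OC[C@@]1(C)C=Cc2cc(C(C)=O)cc(OC)c2O1 | intermediate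
18 | [(2R)-6-acetyl-8-methoxy-2-methyl-2H-chromen-2-yl]methyl (E)-3-(4-acetoxy-3-methoxyphenyl)prop-2-enoate | COc1cc(/C=C/C(=O)OC[C@@]2(C)C=Cc3cc(C(C)=O)cc(OC)c3O2)ccc1OC(C)=O | intermediate
19 | [(2R)-6-acetyl-8-methoxy-2-methyl-2H-chromen-2-yl]methyl (E)-ferulate | COc1cc(/C=C/C(=O)OC[C@@]2(C)C=Cc3cc(C(C)=O)cc(OC)c3O2)ccc1O | target

**Step count**
Total step count: 10.
Longest linear sequence: 6 steps (1, 2, 5, 6, 9, 10). The branch 3, 4, 5, 6, 9, 10 is equally long.

**Steps most likely to fail**

Step 9 (Proposed new method).
- What may go wrong: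
  - The aryl transfer may be too slow with a ketone as the only strong acceptor, because enolisation of the acetyl group drains the base.
  - The alkoxide may instead displace the aryloxide at the neighbouring CH2. That opens the ring and, through re-closure, could erode the enantiopurity.
- Fallback (known chemistry), setting out from 3:
  - 3 is combined with commercial racemic 2-ethenyl-2-methyloxirane F1, Pd2(dba)3·CHCl3 and the enantiomer of N,N'-(cyclohexane-1,2-diyl)bis[2-(diphenylphosphanyl)benzamide] that leads to the (R)-ether, in CH2Cl2 at rt.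
  - This is an asymmetric Tsuji–Trost etherification run as a dynamic kinetic transformation. The alkoxide of the π-allyl intermediate takes the phenol proton and steers the phenoxide to the adjacent, fully substituted terminus.
  - It should give 1-(3-ethenyl-4-{[(2R)-1-hydroxy-2-methylbut-3-en-2-yl]oxy}-5-methoxyphenyl)ethan-1-one F2.
  - Ring-closing metathesis of F2 (second-generation Grubbs catalyst, CH2Cl2, 40 °C) closes the pyran ring and comes back to the route at 17.
  - 17 is then acylated with 13 (Et3N, DMAP, CH2Cl2, 0 °C) to 18.

Step 5.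
- What may go wrong:
  - The volatile oxirane may be lost from the hot mixture.
  - The phenoxide may attack the vinyl terminus (SN2′) instead of the oxirane CH2.
  - The styrene may oligomerise thermally.
- Fallback, setting out from 3:
  - The phenoxide of 3 opens commercial (R)-2-methylglycidol F3 at its oxirane CH2 (K2CO3, DMF, 80 °C). This epoxide is non-volatile and has no allylic position.
  - The product is 1-(4-{[(2R)-2,3-dihydroxy-2-methylpropyl]oxy}-3-ethenyl-5-methoxyphenyl)ethan-1-one F4.
  - Parikh–Doering oxidation (SO3·pyridine, DMSO, Et3N) gives (2S)-3-(4-acetyl-2-ethenyl-6-methoxyphenoxy)-2-hydroxy-2-methylpropanal F5.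
  - Wittig methylenation (MePPh3Br, KHMDS, THF, −78 °C) leads back to the route at 9. The aldehyde reacts far faster than the aryl ketone, which surplus ylide masks as its enolate.
  - Here the aryl ether grows from the oxirane CH2 and the vinyl group from the carbinol carbon, so the opposite enantiomer of the glycidol is needed for the same (R)-9.

Step 3.
- What may go wrong:
  - Elimination from the betaine may be incomplete.
  - The betaine may close to an oxetane.
  - The small, water-soluble diol may be lost on isolation.
- Fallback, setting out from 4: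
  - PhSeCH2Li (from (PhSe)2CH2 and n-BuLi, THF, −78 °C, 2.2 equiv) opens the oxirane at CH2 to the easily handled (2R)-2-methyl-4-(phenylselanyl)butane-1,2-diol F6.
  - H2O2 (THF, 0 °C → rt) oxidises F6 to (2R)-2-methyl-4-(phenylseleninyl)butane-1,2-diol F7.
  - F7 undergoes selenoxide syn-elimination at rt and comes back to the route at 6.

**Further compounds**
F1 | step 9 | rac-2-ethenyl-2-methyloxirane (purchased) | CC1(CO1)C=C
F2 | step 9 | 1-(3-ethenyl-4-{[(2R)-1-hydroxy-2-methylbut-3-en-2-yl]oxy}-5-methoxyphenyl)ethan-1-one | OC[C@](C)(Oc1c(OC)cc(C(C)=O)cc1C=C)C=C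
F3 | step 5 | (R)-2-methylglycidol (purchased) | C[C@@]1(CO)CO1
F4 | step 5 | 1-(4-{[(2R)-2,3-dihydroxy-2-methylpropyl]oxy}-3-ethenyl-5-methoxyphenyl)ethan-1-one | C[C@@](O)(CO)COc1c(OC)cc(C(C)=O)cc1C=C
F5 | step 5 | (2S)-3-(4-acetyl-2-ethenyl-6-methoxyphenoxy)-2-hydroxy-2-methylpropanal | C[C@@](O)(C=O)COc1c(OC)cc(C(C)=O)cc1C=C
F6 | step 3 | (2R)-2-methyl-4-(phenylselanyl)butane-1,2-diol | C[C@](O)(CO)CC[Se]c1ccccc1
F7 | step 3 | (2R)-2-methyl-4-(phenylseleninyl)butane-1,2-diol | C[C@](O)(CO)CC[Se](=O)c1ccccc1
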